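## The problem

(3S,4S,3′R)-4-Hydroxyalloxanthin 16 is a C40 carotenoid in which a C20 heptaene (C8 to C8′, seven E double bonds, methyl groups on C9, C13, C13′ and C9′) lies between two triple bonds (C7≡C8 and C7′≡C8′), each bonded to C6 or C6′ of a 1,1,5-trimethylcyclohexene ring. The rings differ by one oxygen: ring A (C1–C6) carries a trans-3,4-diol whose C4–OH is allylic, ring B (C1′–C6′) only the 3′-OH, so two nearly identical ends must be placed on a symmetric chain without a statistical mixture. C6 and C6′ are fully substituted alkene carbons between C1(CH3)2 and C5–CH3, so the bond to the alkyne is hindered and the ring double bond has to stay at C5=C6. The stereocenters form two groups separated by a rigid 18-carbon spacer and cannot control each other; only C3 can direct C4, while C3 and C3′ have the same spatial sense (the S/R change is a priority effect of O4), so one chiral source can serve both rings. The E double bonds at C9 and C9′, next to the triple bonds, are not sterically favoured over Z and isomerise under heat, light or iodine, so an olefination that gives E/Z mixtures and must be equilibrated puts them at risk. The C4–OH is allylic to a dienyne that runs into the polyene and ionises in acid, and the polyene does not tolerate oxidants, strong electrophiles or long heating. The feature that opens the plan is twofold: the segment C8–C8′ is, atom for atom and with all seven E double bonds, crocetindialdehyde 11 with C8 and C8′ as formyl carbons, and in each ring the only double bond C5=C6 (C5′=C6′) is the enol double bond of a 2,2,6-trimethylcyclohexanone whose carbonyl carbon is C6 (C6′). A formyl group can therefore be turned into C7≡C8–H and joined to an enol triflate at C6 by sp2–sp coupling (the key step), and no double bond of the chain is ever made.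

## Retrosynthesis

16 ⇒ 15. Only the three O–Si bonds are cut. Silyl ethers are preferred to esters or acetals because the last step can then use fluoride, with no acid near the allylic C4–O bond. The forward step must leave the polyene and the three stereocenters untouched.

15 ⇒ 14 + 10. The C6–C7 bond between ring A and its alkyne is cut. The neighbouring cuts are worse: C8–C9 would need a C9 vinyl halide and would touch the labile 9E bond, and C10–C11 or C11=C12 are olefination cuts that create E/Z mixtures. The precursors are a complete ring (triflate 10, both stereocenters set) and the C31 terminal alkyne 14 that already holds ring B and the whole chain. The forward reaction must form a bond at a doubly flanked alkene carbon at room temperature without moving any double bond.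

14 ⇒ 13. The triple bond C7≡C8 is traced back to the C8 formyl group; the one carbon removed is C7. This is the shortest way to reach an sp carbon from the oxidation level that the commercial chain offers. The forward step is a one-carbon homologation that must add to C=O and not deprotonate or isomerise the polyenal.

13 ⇒ 12 + 5. The C6′–C7′ bond is cut in the same way as C6–C7. Ring B is attached first because triflate 5 costs three steps and triflate 10 six, so the more valuable ring enters last. The aldehyde at C8 is a spectator that keeps the two chain ends chemically distinct.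

12 ⇒ 11. The same one-carbon cut at C7′ leads to the symmetric dialdehyde 11. The forward reaction must homologate one of two equivalent formyl groups; stoichiometry (excess, recoverable 11) and the lower electrophilicity of the mono-adduct are relied on.

10 ⇒ 8. The C6–O(triflyl) bond is cut; the enolate 9 of ketone 8 can form in one direction only, because C1 is quaternary and C5 holds the single α-hydrogen. This fixes the ring double bond at C5=C6.

8 ⇒ 7 ⇒ 6 ⇒ 3. The C4–O bond is traced back to an epoxide on the enone double bond of 3, the C5–O bond of which is removed reductively. Epoxidation anti to the C3 silyloxy group sets 4S from 3S, and the C4–O bond is never broken afterwards. Enone 3 is a nine-carbon ring with one stereocenter.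

5 ⇒ 3. The C6′–O(triflyl) bond is cut back to the same enone 3: hydride instead of oxygen is added to the β-carbon (future C4′), giving enolate 4 directly. Both rings thus come from one intermediate.

3 ⇒ 2 ⇒ 1. The O–Si bond and then the carbinol C–H bond are cut, which leads to achiral ketoisophorone 1. The asymmetric reduction of its unhindered carbonyl is the only step of the synthesis that needs absolute stereocontrol.

## Roads not taken

Alternative 1: the most obvious plan cuts C11=C12 and C11′=C12′ (C15 + C10 + C15). The forward key step is a double Wittig reaction of the ring B phosphonium salt A1 and the ring A phosphonium salt A2, one after the other, with the C10 dialdehyde A3. Each Wittig reaction gives an 11E/11Z mixture, and the thermal or iodine equilibration needed to reach all-E also acts on the 9E and 9′E bonds beside the triple bonds. A2 has to be made by ionising a primary allylic alcohol in a molecule that holds a second allylic C–O bond at C4. Two C15 side chains have to be built and functionalised, and A3 still has to be desymmetrised. The chosen plan makes no chain double bond and is shorter.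

Alternative 2: both ring–alkyne bonds are cut at once and the C2 symmetry is kept. The forward key step is a double coupling of one ring triflate (5) with a symmetric diyne to give bis-silyl alloxanthin A4, followed by late allylic oxidation at C4. C4 and C4′ of A4 are indistinguishable, so mono-oxidation is statistical; allylic oxidants also attack the polyene; and the 4S centre would need a further reduction on the complete carotenoid. In the chosen plan the C4 oxygen and its configuration are set on a small ring.

Alternative 3: C6–C7 is made by carbonyl addition instead of cross-coupling. The lithium acetylide of 14 would add to enone 3 to give the tertiary carbinol A5. A Babler–Dauben oxidative 1,3-transposition with pyridinium chlorochromate (C5H5NH[CrO3Cl], hexavalent chromium) would give enone A6, and desilylation with hydroxyl-directed reduction of C4=O would follow. The plan is stereoconvergent at C6 and also starts from 3. Its drawbacks are that it puts an acidic chromium oxidant on a heptaene-diyne, passes through a 3-hydroxy-4-ketone that epimerises at C3 by enolisation, and needs three steps after the union on the most sensitive material where the chosen plan needs one.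

Key step: step 11

Remark: carotenoid numbering is used for ring and chain positions (unprimed = diol end, ring A; primed = ring B end); ketoisophorone 1 and all-E crocetindialdehyde 11 are taken as the commercial compounds.

## Steps

Step 1
Reactants: 1 2,6,6-trimethylcyclohex-2-ene-1,4-dione (ketoisophorone)
Product: 2 (4S)-4-hydroxy-2,6,6-trimethylcyclohex-2-en-1-one
Conditions: RuCl[(S,S)-TsDPEN](p-cymene) (0.5 mol %), HCO2H–Et3N (5:2), CH2Cl2, 25 °C
Reagents that add atoms: none
Why: Asymmetric transfer hydrogenation with a bifunctional Ru–H/N–H catalyst should reduce the unhindered C4 carbonyl and leave C1, which lies between C(CH3)2 and C–CH3; the alkene arm takes the place of the aryl group of an aryl alkyl ketone, so the (S,S)-ligand is expected to give the 4S carbinol (the (R,R)-ligand is used if the sense is found reversed), and this centre becomes C3 of ring A and C3′ of ring B.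

Step 2
Reactants: 2 (4S)-4-hydroxy-2,6,6-trimethylcyclohex-2-en-1-one
Product: 3 (4S)-4-[(tert-butyldimethylsilyl)oxy]-2,6,6-trimethylcyclohex-2-en-1-one
Conditions: TBSCl, imidazole, DMF, 25 °C
Reagents that add atoms: tert-butyldimethylsilyl chloride, CC(C)(C)[Si](C)(C)Cl
Why: Standard silylation of a secondary alcohol; the silyl ether should survive hydride, alkaline peroxide, SmI2, amide bases and the palladium/copper/amine couplings, and it supplies the bulk that directs step 4.

Step 3
Reactants: 3 (4S)-4-[(tert-butyldimethylsilyl)oxy]-2,6,6-trimethylcyclohex-2-en-1-one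
Product: 5 (4R)-4-[(tert-butyldimethylsilyl)oxy]-2,6,6-trimethylcyclohex-1-en-1-yl trifluoromethanesulfonate (ring B triflate), via lithium enolate 4 (not isolated)
Conditions: LiBH(s-Bu)3 (1.1 equiv), THF, −78 °C; then PhNTf2, −78 → 0 °C
Reagents that add atoms: N-phenylbis(trifluoromethanesulfonyl)imide, O=S(=O)(N(c1ccccc1)S(=O)(=O)C(F)(F)F)C(F)(F)F
Why: Conjugate reduction with enolate trapping: the carbonyl carbon is shielded on both sides while the β-carbon (future C4′) bears hydrogen, so the bulky hydride should add 1,4 and give the enolate whose double bond is the future C5′=C6′; O-triflation freezes this regiochemistry, and no stereocenter is formed or touched (the descriptor changes from S to R only by priority).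

Step 4
Reactants: 3 (4S)-4-[(tert-butyldimethylsilyl)oxy]-2,6,6-trimethylcyclohex-2-en-1-one
Product: 6 (1R,5S,6R)-5-[(tert-butyldimethylsilyl)oxy]-1,3,3-trimethyl-7-oxabicyclo[4.1.0]heptan-2-one (epoxide trans to the silyloxy group)
Conditions: H2O2 (30 % aq), NaOH (cat.), MeOH, 0 °C
Reagents that add atoms: hydrogen peroxide, OO
Why: Weitz–Scheffer nucleophilic epoxidation; hydroperoxide adds to the β-carbon (future C4) from the face opposite to the neighbouring pseudoequatorial silyloxy group, as is usual for 4-substituted cyclohex-2-enones, so the new C–O bond is trans to the C3 oxygen and the 4S configuration is set by the 3S centre.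

Step 5
Reactants: 6 (1R,5S,6R)-5-[(tert-butyldimethylsilyl)oxy]-1,3,3-trimethyl-7-oxabicyclo[4.1.0]heptan-2-one
Product: 7 (4S,5S)-4-[(tert-butyldimethylsilyl)oxy]-5-hydroxy-2,2,6-trimethylcyclohexan-1-one (both C6 epimers)
Conditions: SmI2 (2.2 equiv), THF–MeOH, −90 °C
Reagents that add atoms: none
Why: Reductive cleavage of the α C–O bond of an α,β-epoxy ketone by samarium diiodide (ketyl, then enolate and alkoxide, then protonation) gives the β-hydroxy ketone; the C–O bond at the future C4 is not broken, so its configuration is kept, and the epimers at the α-carbon do not matter because this carbon becomes sp2 in step 7.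

Step 6
Reactants: 7 (4S,5S)-4-[(tert-butyldimethylsilyl)oxy]-5-hydroxy-2,2,6-trimethylcyclohexan-1-one
Product: 8 (4S,5S)-4,5-bis[(tert-butyldimethylsilyl)oxy]-2,2,6-trimethylcyclohexan-1-one (both C6 epimers)
Conditions: TBSOTf, 2,6-lutidine, CH2Cl2, −78 → 0 °C
Reagents that add atoms: tert-butyldimethylsilyl trifluoromethanesulfonate, CC(C)(C)[Si](C)(C)OS(=O)(=O)C(F)(F)F
Why: Silylation of a hindered secondary alcohol with the silyl triflate at low temperature, which should avoid dehydration of the β-hydroxy ketone back to the enone; a possible 1,2-silyl shift would be harmless because both oxygens end up silylated.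

Step 7
Reactants: 8 (4S,5S)-4,5-bis[(tert-butyldimethylsilyl)oxy]-2,2,6-trimethylcyclohexan-1-one
Product: 10 (3S,4S)-3,4-bis[(tert-butyldimethylsilyl)oxy]-2,6,6-trimethylcyclohex-1-en-1-yl trifluoromethanesulfonate (ring A triflate), via lithium enolate 9 (not isolated)
Conditions: LiN(i-Pr)2, THF, −78 °C; then N-(5-chloropyridin-2-yl)bis(trifluoromethanesulfonyl)imide, −78 → −20 °C
Reagents that add atoms: N-(5-chloropyridin-2-yl)bis(trifluoromethanesulfonyl)imide, O=S(=O)(N(c1ccc(Cl)cn1)S(=O)(=O)C(F)(F)F)C(F)(F)F
Why: Enolate O-triflation; the ketone has a single α-hydrogen, so only the enolate with the future C5=C6 double bond can form and both C6 epimers of 8 converge; the β-silyloxy group sits equatorial in the diequatorial conformer and is poorly aligned for E1cB loss at −78 °C, and the two carbinol centres are untouched.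

Step 8
Reactants: 11 (2E,4E,6E,8E,10E,12E,14E)-2,6,11,15-tetramethylhexadeca-2,4,6,8,10,12,14-heptaenedial (crocetindialdehyde)
Product: 12 (2E,4E,6E,8E,10E,12E,14E)-2,6,11,15-tetramethylheptadeca-2,4,6,8,10,12,14-heptaen-16-ynal
Conditions: Me3SiCHN2 (1 equiv), LiN(i-Pr)2 (1 equiv), THF, −78 °C; added to 11 (3 equiv) in THF, −78 → 25 °C, dark; unreacted 11 recovered
Reagents that add atoms: trimethylsilyldiazomethane, C[Si](C)(C)C=[N+]=[N-]
Why: Colvin rearrangement: the lithiated diazo reagent adds to one formyl group, Peterson-type elimination gives a diazoalkene, loss of N2 and a 1,2-hydrogen shift of the alkylidene carbene give the terminal alkyne, the diazo carbon becoming C7′; mono-reaction is favoured by the excess of 11 and by the lower electrophilicity of the remaining formyl group once its acceptor partner at the other chain end is gone, and no double bond is formed or isomerised.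

Step 9
Reactants: 12 (2E,4E,6E,8E,10E,12E,14E)-2,6,11,15-tetramethylheptadeca-2,4,6,8,10,12,14-heptaen-16-ynal; 5 (4R)-4-[(tert-butyldimethylsilyl)oxy]-2,6,6-trimethylcyclohex-1-en-1-yl trifluoromethanesulfonate
Product: 13 (2E,4E,6E,8E,10E,12E,14E)-17-[(4R)-4-[(tert-butyldimethylsilyl)oxy]-2,6,6-trimethylcyclohex-1-en-1-yl]-2,6,11,15-tetramethylheptadeca-2,4,6,8,10,12,14-heptaen-16-ynal
Conditions: Pd(PPh3)4 (5 mol %), CuI (10 mol %), Et3N, THF, 25 °C, argon, dark
Reagents that add atoms: none
Why: Sonogashira coupling of a 2,6,6-trimethylcyclohexenyl triflate with a terminal enyne, a combination with close precedent; it forms C6′–C7′ with the ring double bond fixed at C5′=C6′, the tertiary amine does not condense with the aldehyde, and the aldehyde keeps the other chain end distinct for step 10.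

Step 10
Reactants: 13 (2E,4E,6E,8E,10E,12E,14E)-17-[(4R)-4-[(tert-butyldimethylsilyl)oxy]-2,6,6-trimethylcyclohex-1-en-1-yl]-2,6,11,15-tetramethylheptadeca-2,4,6,8,10,12,14-heptaen-16-ynal
Product: 14 tert-butyldimethyl{[(1R)-3,5,5-trimethyl-4-[(3E,5E,7E,9E,11E,13E,15E)-3,7,12,16-tetramethyloctadeca-3,5,7,9,11,13,15-heptaene-1,17-diyn-1-yl]cyclohex-3-en-1-yl]oxy}silane
Conditions: Me3SiCHN2 (1.3 equiv), LiN(i-Pr)2 (1.3 equiv), THF, −78 → 25 °C, dark
Reagents that add atoms: trimethylsilyldiazomethane, C[Si](C)(C)C=[N+]=[N-]
Why: Second Colvin rearrangement, now on the only formyl group left; carbonyl addition at −78 °C should be faster than deprotonation of the polyenal, the silyl ether and the internal alkyne are inert, and the new carbon is C7.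

Step 11
Reactants: 14 tert-butyldimethyl{[(1R)-3,5,5-trimethyl-4-[(3E,5E,7E,9E,11E,13E,15E)-3,7,12,16-tetramethyloctadeca-3,5,7,9,11,13,15-heptaene-1,17-diyn-1-yl]cyclohex-3-en-1-yl]oxy}silane; 10 (3S,4S)-3,4-bis[(tert-butyldimethylsilyl)oxy]-2,6,6-trimethylcyclohex-1-en-1-yl trifluoromethanesulfonate
Product: 15 (3S,4S,3′R)-3,4,3′-tris[(tert-butyldimethylsilyl)oxy]-7,8,7′,8′-tetradehydro-β,β-carotene (all-E)
Conditions: Pd(PPh3)4 (5 mol %), CuI (10 mol %), Et3N, THF–DMF, 25 °C, argon, dark; 10 in slight excess
Reagents that add atoms: none
Why: Sonogashira coupling: zerovalent palladium inserts into the C6–O bond of enol triflate 10, CuI and Et3N convert the terminal alkyne of 14 into its monovalent copper acetylide, and transmetalation followed by reductive elimination forms the C6–C7 bond. The closest known reaction type is the coupling of 2,6,6-trimethylcyclohexenyl triflates with terminal enynes, which tolerates the same flanking C1(CH3)2 and C5–CH3 groups. No ring is closed and no stereocenter is created; C3, C4 and C3′ are carried in and the step only has to leave them and the seven E double bonds as they are. The position of the ring double bond (C5=C6) was fixed by the enolate regiochemistry of 10 and cannot move, because C1 is quaternary. Chemoselectivity for the vinylic C–O(triflyl) bond over the allylic C4–O(silyl) bond follows from the easy oxidative addition at the triflate and the poor leaving-group ability of a silyloxide. Cross-coupling has to outrun oxidative dimerisation of the alkyne, which exclusion of oxygen and a small excess of 10 should secure, and room temperature in the dark avoids E/Z isomerisation at C9 and C9′. With this step the whole C40 skeleton, both triple bonds and all three stereocenters are in place, and only desilylation remains.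

Step 12
Reactants: 15 (3S,4S,3′R)-3,4,3′-tris[(tert-butyldimethylsilyl)oxy]-7,8,7′,8′-tetradehydro-β,β-carotene
Product: 16 (3S,4S,3′R)-7,8,7′,8′-tetradehydro-β,β-carotene-3,4,3′-triol ((3S,4S,3′R)-4-hydroxyalloxanthin, all-E)
Conditions: n-Bu4NF, AcOH, THF, 25 °C, argon, dark
Reagents that add atoms: none
Why: Fluoride-induced cleavage of the three silyl ethers under acetic acid buffering; no strong acid is present, so the allylic C4–OH should not ionise, and no stereocenter or double bond is involved.

## Compound list

1 | 2,6,6-trimethylcyclohex-2-ene-1,4-dione (ketoisophorone) | CC1=CC(=O)CC(C)(C)C1=O | starting material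
2 | (4S)-4-hydroxy-2,6,6-trimethylcyclohex-2-en-1-one | CC1=C[C@@H](O)CC(C)(C)C1=O | intermediate
3 | (4S)-4-[(tert-butyldimethylsilyl)oxy]-2,6,6-trimethylcyclohex-2-en-1-one | CC1=C[C@@H](O[Si](C)(C)C(C)(C)C)CC(C)(C)C1=O | intermediate
4 | lithium (4R)-4-[(tert-butyldimethylsilyl)oxy]-2,6,6-trimethylcyclohex-1-en-1-olate | CC1=C([O-])C(C)(C)C[C@H](O[Si](C)(C)C(C)(C)C)C1.[Li+] | intermediate
5 | (4R)-4-[(tert-butyldimethylsilyl)oxy]-2,6,6-trimethylcyclohex-1-en-1-yl trifluoromethanesulfonate | CC1=C(OS(=O)(=O)C(F)(F)F)C(C)(C)C[C@H](O[Si](C)(C)C(C)(C)C)C1 | intermediate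
6 | (1R,5S,6R)-5-[(tert-butyldimethylsilyl)oxy]-1,3,3-trimethyl-7-oxabicyclo[4.1.0]heptan-2-one | CC1(C)C[C@H](O[Si](C)(C)C(C)(C)C)[C@H]2O[C@@]2(C)C1=O | intermediate
7 | (4S,5S)-4-[(tert-butyldimethylsilyl)oxy]-5-hydroxy-2,2,6-trimethylcyclohexan-1-one (both C6 epimers) | CC1(C)C[C@H](O[Si](C)(C)C(C)(C)C)[C@@H](O)C(C)C1=O | intermediate
8 | (4S,5S)-4,5-bis[(tert-butyldimethylsilyl)oxy]-2,2,6-trimethylcyclohexan-1-one (both C6 epimers) | CC1(C)C[C@H](O[Si](C)(C)C(C)(C)C)[C@@H](O[Si](C)(C)C(C)(C)C)C(C)C1=O | intermediate
9 | lithium (3S,4S)-3,4-bis[(tert-butyldimethylsilyl)oxy]-2,6,6-trimethylcyclohex-1-en-1-olate | CC1(C)C[C@H](O[Si](C)(C)C(C)(C)C)[C@@H](O[Si](C)(C)C(C)(C)C)C(C)=C1[O-].[Li+] | intermediate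
10 | (3S,4S)-3,4-bis[(tert-butyldimethylsilyl)oxy]-2,6,6-trimethylcyclohex-1-en-1-yl trifluoromethanesulfonate | CC1(C)C[C@H](O[Si](C)(C)C(C)(C)C)[C@@H](O[Si](C)(C)C(C)(C)C)C(C)=C1OS(=O)(=O)C(F)(F)F | intermediate
11 | (2E,4E,6E,8E,10E,12E,14E)-2,6,11,15-tetramethylhexadeca-2,4,6,8,10,12,14-heptaenedial (crocetindialdehyde) | O=C/C(C)=C/C=C/C(C)=C/C=C/C=C(C)/C=C/C=C(C)/C=O | starting material
12 | (2E,4E,6E,8E,10E,12E,14E)-2,6,11,15-tetramethylheptadeca-2,4,6,8,10,12,14-heptaen-16-ynal | C#C/C(C)=C/C=C/C(C)=C/C=C/C=C(C)/C=C/C=C(C)/C=O | intermediate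
13 | (2E,4E,6E,8E,10E,12E,14E)-17-[(4R)-4-[(tert-butyldimethylsilyl)oxy]-2,6,6-trimethylcyclohex-1-en-1-yl]-2,6,11,15-tetramethylheptadeca-2,4,6,8,10,12,14-heptaen-16-ynal | CC1=C(C#C/C(C)=C/C=C/C(C)=C/C=C/C=C(C)/C=C/C=C(C)/C=O)C(C)(C)C[C@H](O[Si](C)(C)C(C)(C)C)C1 | intermediate
14 | tert-butyldimethyl{[(1R)-3,5,5-trimethyl-4-[(3E,5E,7E,9E,11E,13E,15E)-3,7,12,16-tetramethyloctadeca-3,5,7,9,11,13,15-heptaene-1,17-diyn-1-yl]cyclohex-3-en-1-yl]oxy}silane | CC1=C(C#C/C(C)=C/C=C/C(C)=C/C=C/C=C(C)/C=C/C=C(C)/C#C)C(C)(C)C[C@H](O[Si](C)(C)C(C)(C)C)C1 | intermediate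
15 | (3S,4S,3′R)-3,4,3′-tris[(tert-butyldimethylsilyl)oxy]-7,8,7′,8′-tetradehydro-β,β-carotene (all-E) | CC1=C(C#C/C(C)=C/C=C/C(C)=C/C=C/C=C(C)/C=C/C=C(\C)C#CC2=C(C)[C@H](O[Si](C)(C)C(C)(C)C)[C@@H](O[Si](C)(C)C(C)(C)C)CC2(C)C)C(C)(C)C[C@H](O[Si](C)(C)C(C)(C)C)C1 | intermediate
16 | (3S,4S,3′R)-4-hydroxyalloxanthin | CC1=C(C#C/C(C)=C/C=C/C(C)=C/C=C/C=C(C)/C=C/C=C(\C)C#CC2=C(C)[C@H](O)[C@@H](O)CC2(C)C)C(C)(C)C[C@H](O)C1 | target

## Step count and risks

Total step count: 12. Longest linear sequence: 8 steps (steps 1, 2, 4, 5, 6, 7, 11, 12).

Step 11 (key step). The most likely failure is slow oxidative addition at the triflate carbon, which is flanked by C1(CH3)2 and C5–CH3 and now also by a bulky allylic silyl ether. Oxidative dimerisation of the alkyne and slow decay of the polyene would then take over. The fallback makes the C6–C7 bond by carbonyl addition instead of cross-coupling. It sets out from alkyne 14 and ketone 8: 14 is deprotonated with LiN(SiMe3)2 at −78 °C, transmetalated with CeCl3 and added to 8 to give the tertiary propargylic alcohol F1. F1 is dehydrated with POCl3 in pyridine; elimination can only go toward C5 because C1 is quaternary. The fallback returns to the route at 15.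

Step 8. The risk is over-reaction at the second formyl group, made worse if 11 dissolves poorly at low temperature so that dissolved molecules meet a local excess of reagent. The fallback gives up the mono-homologation: 11 is treated with 2.5 equivalents of the lithiated diazo reagent to give the symmetric heptaenediyne F2. F2 is then used in threefold excess in the coupling with triflate 5 under the conditions of step 9, so that mono-coupling prevails and surplus F2 is recovered. The fallback sets out from 11 and returns at 14, bypassing 12 and 13.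

Step 7. The risk is E1cB loss of the silyloxy group next to the enolate (back to an enone), or failure to remove the hindered tertiary α-hydrogen. The fallback generates the enolate reductively. It sets out from epoxy ketone 6, which is treated with lithium 4,4′-di-tert-butylbiphenylide (2.2 equiv) in THF at −78 °C. This gives the enolate together with the neighbouring lithium alkoxide, whose oxide cannot leave. Trapping with the same pyridyl triflimide gives the hydroxy triflate F3, and silylation with TBSOTf and 2,6-lutidine returns to the route at 10.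

Step 3. The risk is competing 1,2-hydride addition, or sluggish O-triflation of the boron-bound enolate. The fallback separates reduction and enolate formation. It sets out from 3, which is hydrogenated over Pd/C in ethyl acetate to the saturated ketone F4 (both C6 epimers). Deprotonation with LiN(i-Pr)2 and trapping with PhNTf2 returns to the route at 5.

Step 10. The risk is deprotonation of the polyenal at a vinylogous methyl group by the lithiated diazo reagent instead of carbonyl addition, or side reactions of the alkylidene carbene with the neighbouring double bond. The fallback is the two-stage Corey–Fuchs sequence. It sets out from 13, which is converted with CBr4 and PPh3 at 0 °C into the 1,1-dibromoalkene F5. Treatment with n-BuLi (2.1 equiv) at −78 °C and protonation returns to the route at 14.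

## Further compounds

F1 | step 11 | tertiary propargylic alcohol from 14 and 8: 1-alkynyl-(3S,4S)-3,4-bis[(tert-butyldimethylsilyl)oxy]-2,6,6-trimethylcyclohexan-1-ol carrying the C31 chain of 14 (epimers at C1 and C2 of the cyclohexanol) | CC1C(O)(C#C/C(C)=C/C=C/C(C)=C/C=C/C=C(C)/C=C/C=C(\C)C#CC2=C(C)C[C@@H](O[Si](C)(C)C(C)(C)C)CC2(C)C)C(C)(C)C[C@H](O[Si](C)(C)C(C)(C)C)[C@H]1O[Si](C)(C)C(C)(C)C
F2 | step 8 | (3E,5E,7E,9E,11E,13E,15E)-3,7,12,16-tetramethyloctadeca-3,5,7,9,11,13,15-heptaene-1,17-diyne | C#C/C(C)=C/C=C/C(C)=C/C=C/C=C(C)/C=C/C=C(C)/C#C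
F3 | step 7 | (3S,4S)-4-[(tert-butyldimethylsilyl)oxy]-3-hydroxy-2,6,6-trimethylcyclohex-1-en-1-yl trifluoromethanesulfonate | CC1(C)C[C@H](O[Si](C)(C)C(C)(C)C)[C@@H](O)C(C)=C1OS(=O)(=O)C(F)(F)F
F4 | step 3 | (4R)-4-[(tert-butyldimethylsilyl)oxy]-2,2,6-trimethylcyclohexan-1-one (both C6 epimers) | CC1C(=O)C(C)(C)C[C@H](O[Si](C)(C)C(C)(C)C)C1
F5 | step 10 | 1,1-dibromoalkene of 13: tert-butyl{[(1R)-4-[(3E,5E,7E,9E,11E,13E,15E)-18,18-dibromo-3,7,12,16-tetramethyloctadeca-3,5,7,9,11,13,15,17-octaen-1-yn-1-yl]-3,5,5-trimethylcyclohex-3-en-1-yl]oxy}dimethylsilane | CC1=C(C#C/C(C)=C/C=C/C(C)=C/C=C/C=C(C)/C=C/C=C(C)/C=C(Br)Br)C(C)(C)C[C@H](O[Si](C)(C)C(C)(C)C)C1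
A1 | alternative 1 | [(2E)-5-[(4R)-4-hydroxy-2,6,6-trimethylcyclohex-1-en-1-yl]-3-methylpent-2-en-4-yn-1-yl]triphenylphosphonium bromide | CC1=C(C#C/C(C)=C/C[P+](c2ccccc2)(c2ccccc2)c2ccccc2)C(C)(C)C[C@H](O)C1.[Br-]
A2 | alternative 1 | [(2E)-5-[(3S,4S)-3,4-dihydroxy-2,6,6-trimethylcyclohex-1-en-1-yl]-3-methylpent-2-en-4-yn-1-yl]triphenylphosphonium bromide | CC1=C(C#C/C(C)=C/C[P+](c2ccccc2)(c2ccccc2)c2ccccc2)C(C)(C)C[C@H](O)[C@H]1O.[Br-]
A3 | alternative 1 | (2E,4E,6E)-2,7-dimethylocta-2,4,6-trienedial | O=C/C(C)=C/C=C/C=C(C)/C=O
A4 | alternative 2 | (3R,3′R)-3,3′-bis[(tert-butyldimethylsilyl)oxy]-7,8,7′,8′-tetradehydro-β,β-carotene (bis-silyl alloxanthin) | CC1=C(C#C/C(C)=C/C=C/C(C)=C/C=C/C=C(C)/C=C/C=C(\C)C#CC2=C(C)C[C@@H](O[Si](C)(C)C(C)(C)C)CC2(C)C)C(C)(C)C[C@H](O[Si](C)(C)C(C)(C)C)C1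
A5 | alternative 3 | tertiary carbinol from 3 and the acetylide of 14: (4S)-4-[(tert-butyldimethylsilyl)oxy]-2,6,6-trimethylcyclohex-2-en-1-ol carrying the C31 alkynyl chain of 14 at C1 (both C1 epimers) | CC1=C[C@@H](O[Si](C)(C)C(C)(C)C)CC(C)(C)C1(O)C#C/C(C)=C/C=C/C(C)=C/C=C/C=C(C)/C=C/C=C(\C)C#CC1=C(C)C[C@@H](O[Si](C)(C)C(C)(C)C)CC1(C)C
A6 | alternative 3 | (3S,3′R)-3,3′-bis[(tert-butyldimethylsilyl)oxy]-7,8,7′,8′-tetradehydro-β,β-caroten-4-one | CC1=C(C#C/C(C)=C/C=C/C(C)=C/C=C/C=C(C)/C=C/C=C(\C)C#CC2=C(C)C[C@@H](O[Si](C)(C)C(C)(C)C)CC2(C)C)C(C)(C)C[C@H](O[Si](C)(C)C(C)(C)C)C1=O
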